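- Watch the small charge: 1 mol% of free catalyst carries this flask, Saturday's run, which is followed up to 5.00 d and asked about at 8.0 d.

| flask | starting material | reagent | second substrate | free catalyst | temperature | remark | time |
|---|---|---|---|---|---|---|---|
| Saturday's | 0.10 M | 1.05 equiv | 0.50 equiv | 1 mol% | 80 °C | the very flask that is asked about, followed so far |  |
| Wednesday's | 0.10 M | 1.05 equiv | 0.50 equiv | 1 mol% | 65 °C | run made earlier |  |
| flask | 0.10 M | 1.05 equiv | 0.500 equiv | 1 mol% | 80 °C |  | 8.0 d |

| run | time / d | target / % |
|---|---|---|
| Saturday's | 0.625 | 25.8 |
| Saturday's | 1.25 | 38.9 |
| Saturday's | 2.08 | 43.2 |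
| Saturday's | 3.00 | 47.5 |
| Saturday's | 4.00 | 48.7 |
| Saturday's | 5.00 | 49.4 |
| Wednesday's | 1.25 | 27.9 |
| Wednesday's | 2.50 | 37.1 |
| Wednesday's | 4.00 | 46.0 |
| Wednesday's | 6.00 | 52.4 |
| Wednesday's | 8.00 | 54.8 |
| Wednesday's | 10.0 | 57.0 |

(standard deviation of a reading: 1 percentage point)

- ash: at 8.0 d take out 90 % of the target then present, then wait 2.5 d
- alder: change nothing and wait 2.5 d more
- birch: at 8.0 d add reagent, 100 % of the amount charged, then wait 2.5 d
- cedar: at 8.0 d raise the temperature by 20 K, then wait 2.5 d
- elm: at 8.0 d add free catalyst, 100 % of the amount charged, then wait 2.5 d

- target that was removed still counts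
- the numbers in the tables scatter by 1 percentage point (one standard deviation)
- additions bring no volume worth counting

- target, in percent of the starting material first charged, at 8.0 d
- the option that brings most further target ("none" if no option brings more than 2 percentage points) (ash / alder / birch / cedar / elm / none)
- target present, with what was taken out counted in, in percent of the starting material first charged, after ash
- target present, with what was taken out counted in, in percent of the starting material first charged, after cedar

- Start with the bench rule for a first-order climb (pseudo-first-order, reagent taken as steady). Let L be the natural logarithm of starting material charged over starting material left, reading what is gone as target. The first reading gives L = 0.298, so a half-life of 1.45 d. Then 5.52 half-lives fit into 8.0 d, which promises nearly all of the starting material converted.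
- Find the border with a ratio: L over its straight line from the first reading. In Saturday's run it is 0.825 at 1.25 d and 0.285 at 5.00 d, so drop the rule early.
- Let the pace fade exponentially at rate d and integrate: L = reach × (1 − exp(−d × time)).
- Take the last reading as 0.681: this is the reach, the height at which L stops climbing for one charge of catalyst. The first reading then gives d = 0.922 d⁻¹, so the pace halves every 0.752 d.
- Do not read the reach as a ceiling set by the charges: Wednesday's cooler run climbs higher than Saturday's, to 57.0 %.
- My own reckoning puts the target at 8.0 d at 49.4 %, lower than the forecast's 50.2 %.
- The forecast chooses elm, with 50.5 % after ash and 50.5 % after cedar. In its words: “Waiting, removing target, more reagent or heating do almost nothing.”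
- The flask gives 51.0 % and best option elm, which brings 5.4 percentage points. With what was taken out counted in, ash ends at 51.2 %; cedar ends at 51.0 %.

    free catalyst → spent catalyst A (k = 0.00410 h⁻¹, Ea = 113 kJ mol⁻¹)
    free catalyst + target → spent catalyst B (k = 0.380 M⁻¹ h⁻¹, Ea = 101 kJ mol⁻¹)
    starting material + reagent + free catalyst → free catalyst + target (k = 290 M⁻² h⁻¹, Ea = 51.0 kJ mol⁻¹)
    second substrate + reagent + free catalyst → free catalyst + second product (k = 450 M⁻² h⁻¹, Ea = 65.0 kJ mol⁻¹)
    (constants at 80 °C)

- The flask has come to rest at 8.0 d with free catalyst at 1.74 % of the catalyst charged, while starting material stands at 48.3 % and reagent at 18.5 %, each of its own charge. Its L, reckoned from the target, is 0.713 against the reach of 0.681. Waiting 2.5 d more brings 0.14 points, and at 80.0 d the target reads 51.2 %, so length of run is not the thing to change.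
- Carry the reach to the neighbour flask with 4.20 equiv of reagent, assuming that the reach goes with the reagent charge while the fade rate and the other charges stay as they are. The estimate is then 2.72, which gives 93.4 % target; that neighbour flask gives 93.7 % at 8.0 d.

The numbers in the tables are calculated with constants of no real substance; the scatter is artificial.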